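**Retrosynthetic overview**

- The target is 5,8-dihydroxy-7-methoxy-6-prenyl-2',4',5'-trimethoxyisoflavone. The C8 oxygen and the C6 prenyl group are added last through the 5,8-quinone: Teuber oxidation of the 5-phenol, then prenylstannane/BF3 at C6, the only free quinone carbon.
- The strategy rests on C2 of ring C, a CH bonded only to O1 and C3. It is taken from the carbon of an ortho methoxy group of a 2,4,6-trimethoxyphenyl ketone, and ring C closes by forming C2–C3 through rhodium carbene insertion into that O–CH3 bond. This gives the isoflavanone, which DDQ dehydrogenates to the isoflavone.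
- The diazo ketone comes from a deoxybenzoin by diazo transfer. The deoxybenzoin comes from 2-lithio-1,3,5-trimethoxybenzene and the Weinreb amide of (2-silyloxy-4,5-dimethoxyphenyl)acetic acid, made from 3,4-dimethoxyphenol and glyoxylic acid via the benzofuranone.
- Ring order: rings A and B are bought as arenes; ring C is the only ring built.

Key step: step 7

Assumption: the target is achiral, so no stereocentre has to be set; the carbinol carbon of 3 and C3 of 12 are racemic and are removed in steps 2 and 8. Glyoxylic acid is used as its commercial 50% aqueous solution. Isoflavone numbering (O1, C2, C3, C4, C4a, C5–C8, C8a; ring B primed) is used throughout.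

**Route**

Step 1
Reactants: 1 3,4-dimethoxyphenol; 2 glyoxylic acid
Product: 3 2-hydroxy-2-(2-hydroxy-4,5-dimethoxyphenyl)acetic acid (racemic)
Conditions: NaOH (2.2 equiv), H2O, 0 °C → rt, N2; then aq. HCl to pH 1
Reagents that add atoms: none
Why: Base-mediated hydroxyalkylation of the phenoxide by glyoxylate (electrophilic aromatic substitution) should occur at C6, the unhindered position ortho to the phenoxide (para is blocked by OMe), giving the racemic mandelic acid whose carbinol centre is removed in step 2.

Step 2
Reactants: 3 2-hydroxy-2-(2-hydroxy-4,5-dimethoxyphenyl)acetic acid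
Product: 5 5,6-dimethoxy-1-benzofuran-2(3H)-one, via (2-hydroxy-4,5-dimethoxyphenyl)acetic acid 4 (not isolated)
Conditions: H2 (3 atm), 10% Pd/C, AcOH, cat. H2SO4, 60 °C; filter; then TsOH (cat.), PhMe, reflux (Dean–Stark)
Reagents that add atoms: none
Why: Acid-promoted benzylic hydrogenolysis of the mandelic C–OH (assisted by the para methoxy and ortho hydroxy groups) followed by acid-catalysed lactonisation of the o-hydroxyphenylacetic acid should give the five-membered aryl lactone.

Step 3
Reactants: 5 5,6-dimethoxy-1-benzofuran-2(3H)-one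
Product: 6 2-(2-hydroxy-4,5-dimethoxyphenyl)-N-methoxy-N-methylacetamide
Conditions: MeNH(OMe)·HCl (3 equiv), AlMe3 (3 equiv), CH2Cl2, 0 °C → rt; cold dilute aq. HCl work-up
Reagents that add atoms: N,O-dimethylhydroxylamine hydrochloride, CNOC.Cl
Why: Weinreb aminolysis of an activated aryl lactone by the aluminium amide should open the ring to the Weinreb amide and free the phenol in one operation, avoiding selective protection of a hydroxy acid.

Step 4
Reactants: 6 2-(2-hydroxy-4,5-dimethoxyphenyl)-N-methoxy-N-methylacetamide
Product: 7 2-[4,5-dimethoxy-2-(triisopropylsilyloxy)phenyl]-N-methoxy-N-methylacetamide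
Conditions: TIPSCl, imidazole, DMF, rt → 40 °C
Reagents that add atoms: chlorotriisopropylsilane, CC(C)[Si](Cl)(C(C)C)C(C)C
Why: Standard silylation of a phenol gives a triisopropylsilyl ether that should tolerate the aryllithium, DBU and carbene steps and that has no C–H bond α to oxygen.

Step 5
Reactants: 7 2-[4,5-dimethoxy-2-(triisopropylsilyloxy)phenyl]-N-methoxy-N-methylacetamide; 8 1,3,5-trimethoxybenzene
Product: 10 2-[4,5-dimethoxy-2-(triisopropylsilyloxy)phenyl]-1-(2,4,6-trimethoxyphenyl)ethanone, via 2-lithio-1,3,5-trimethoxybenzene 9 (not isolated)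
Conditions: 8 (2.2 equiv), n-BuLi (2.1 equiv), TMEDA, THF, 0 °C → rt; then 7, −78 → 0 °C; aq. NH4Cl
Reagents that add atoms: none
Why: Directed ortho-lithiation between two methoxy groups and acylation of the aryllithium by the Weinreb amide (Weinreb ketone synthesis) should give the deoxybenzoin, the chelated tetrahedral intermediate preventing over-addition and the excess aryllithium compensating for α-deprotonation.

Step 6
Reactants: 10 2-[4,5-dimethoxy-2-(triisopropylsilyloxy)phenyl]-1-(2,4,6-trimethoxyphenyl)ethanone
Product: 11 2-diazo-2-[4,5-dimethoxy-2-(triisopropylsilyloxy)phenyl]-1-(2,4,6-trimethoxyphenyl)ethanone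
Conditions: 4-acetamidobenzenesulfonyl azide, DBU, MeCN, 0 °C → rt
Reagents that add atoms: 4-acetamidobenzenesulfonyl azide, CC(=O)Nc1ccc(S(=O)(=O)N=[N+]=[N-])cc1
Why: Regitz diazo transfer to the benzylic methylene of a deoxybenzoin, activated by both the ketone and the aryl group, should give the aryl diazo ketone directly.

Step 7
Reactants: 11 2-diazo-2-[4,5-dimethoxy-2-(triisopropylsilyloxy)phenyl]-1-(2,4,6-trimethoxyphenyl)ethanone
Product: 12 3-[4,5-dimethoxy-2-(triisopropylsilyloxy)phenyl]-5,7-dimethoxychroman-4-one (racemic)
Conditions: Rh2(OAc)4 (2 mol%), CH2Cl2, 40 °C, slow addition of 11 by syringe pump, high dilution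
Reagents that add atoms: none
Why: Proposed new method: Rh2(OAc)4 (divalent rhodium) should take N2 from 11 to give an electrophilic rhodium aryl(acyl)carbene at the future C3, stabilised by the electron-rich ring B donor and the ketone acceptor, which attacks a C–H bond of an ortho methoxy group of ring A through a six-membered, hydride-transfer-like transition state in which the ether oxygen stabilises the developing positive charge. The closest known reaction types are the Rh2(OAc)4-catalysed 1,6 C–H insertion of α-diazo ketones into ortho O–CH2R groups that gives chroman-4-ones and the insertion of donor/acceptor rhodium carbenes into the primary C–H bonds of methyl ethers; closure of a chromanone by acyl carbene insertion into an aryl O–CH3 group has not been shown. Ring C is closed by this 1,6 C–H insertion, which forms the C2–C3 bond, the former methoxy carbon becoming C2 and its oxygen O1. The new C3 stereocentre forms without control (achiral catalyst, racemic) and is removed by the dehydrogenation of step 8. The step needs insertion into the ring A methoxy in preference to other carbene outlets: the two ortho methoxy groups of the symmetric 2,4,6-trimethoxyphenyl ketone are equivalent so only one isoflavanone can form, the ring B ortho oxygen is a silyl ether with no C–H α to oxygen so the five-membered insertion to a dihydrobenzofuran is excluded, oxonium ylide formation at the methoxy oxygen is reversible and a methyl group has no easy onward shift, and slow addition at low concentration suppresses carbene dimerisation.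

Step 8
Reactants: 12 3-[4,5-dimethoxy-2-(triisopropylsilyloxy)phenyl]-5,7-dimethoxychroman-4-one
Product: 13 3-[4,5-dimethoxy-2-(triisopropylsilyloxy)phenyl]-5,7-dimethoxychromen-4-one
Conditions: DDQ (1.5 equiv), 1,4-dioxane, reflux
Reagents that add atoms: none
Why: DDQ dehydrogenation of an isoflavanone (hydride abstraction from C2 next to the ring oxygen, then loss of the C3 proton) should give the isoflavone and erase the racemic C3 centre while the 2'-oxygen is still silylated and cannot cyclise onto C2.

Step 9
Reactants: 13 3-[4,5-dimethoxy-2-(triisopropylsilyloxy)phenyl]-5,7-dimethoxychromen-4-one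
Product: 15 5,7-dimethoxy-3-(2,4,5-trimethoxyphenyl)chromen-4-one, via caesium phenoxide 14 (not isolated)
Conditions: CsF (3 equiv), MeI (5 equiv), DMF, rt
Reagents that add atoms: iodomethane, CI
Why: Fluoride-induced cleavage of the aryl silyl ether with in situ Williamson O-methylation of the phenoxide should give the 2'-methyl ether without accumulating the free 2'-hydroxyisoflavone.

Step 10
Reactants: 15 5,7-dimethoxy-3-(2,4,5-trimethoxyphenyl)chromen-4-one
Product: 16 5-hydroxy-7-methoxy-3-(2,4,5-trimethoxyphenyl)chromen-4-one
Conditions: BCl3 (1.2 equiv), CH2Cl2, −78 → 0 °C; then H2O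
Reagents that add atoms: none
Why: Chelation-controlled ether cleavage: BCl3 bound to the C4 carbonyl should remove only the peri 5-methyl ether through a six-membered boron chelate, leaving the 7-, 2'-, 4'- and 5'-methyl ethers.

Step 11
Reactants: 16 5-hydroxy-7-methoxy-3-(2,4,5-trimethoxyphenyl)chromen-4-one
Product: 17 7-methoxy-3-(2,4,5-trimethoxyphenyl)chromene-4,5,8-trione
Conditions: ON(SO3K)2 (potassium nitrosodisulfonate, 3 equiv), aq. KH2PO4, acetone–H2O, rt
Reagents that add atoms: potassium nitrosodisulfonate, [K+].[K+].[O]N(S(=O)(=O)[O-])S(=O)(=O)[O-]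
Why: Teuber oxidation: the nitroxyl radical should oxidise the 5-phenol and a second equivalent should deliver oxygen to the free para position C8, giving the 5,8-para-quinone without touching the aryl methyl ethers of ring B.

Step 12
Reactants: 17 7-methoxy-3-(2,4,5-trimethoxyphenyl)chromene-4,5,8-trione
Product: 18 5,8-dihydroxy-7-methoxy-6-(3-methylbut-2-enyl)-3-(2,4,5-trimethoxyphenyl)chromen-4-one (target)
Conditions: tributyl(3-methylbut-2-enyl)stannane (1.5 equiv), BF3·OEt2 (3 equiv), CH2Cl2, −78 → −40 °C; then H2O, work-up under N2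
Reagents that add atoms: tributyl(3-methylbut-2-enyl)stannane, CCCC[Sn](CCCC)(CCCC)CC=C(C)C
Why: Lewis acid-promoted allylstannane allylation of a quinone (Naruta-type): C6 is the only unsubstituted quinone carbon, BF3 chelated between the C4 and C5 carbonyls should activate the C5 side, the prenyl group should arrive with its primary carbon on C6 (carbonyl addition at the substituted terminus followed by [3,3] shift, or direct conjugate addition), and tautomerisation gives the hydroquinone target.

**Compound list**

1 | 3,4-dimethoxyphenol | COc1ccc(O)cc1OC | starting material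
2 | glyoxylic acid | O=CC(=O)O | starting material
3 | 2-hydroxy-2-(2-hydroxy-4,5-dimethoxyphenyl)acetic acid (racemic) | COc1cc(O)c(C(O)C(=O)O)cc1OC | intermediate
4 | (2-hydroxy-4,5-dimethoxyphenyl)acetic acid (not isolated) | COc1cc(O)c(CC(=O)O)cc1OC | intermediate
5 | 5,6-dimethoxy-1-benzofuran-2(3H)-one | COc1cc2c(cc1OC)OC(=O)C2 | intermediate
6 | 2-(2-hydroxy-4,5-dimethoxyphenyl)-N-methoxy-N-methylacetamide | COc1cc(O)c(CC(=O)N(C)OC)cc1OC | intermediate
7 | 2-[4,5-dimethoxy-2-(triisopropylsilyloxy)phenyl]-N-methoxy-N-methylacetamide | COc1cc(O[Si](C(C)C)(C(C)C)C(C)C)c(CC(=O)N(C)OC)cc1OC | intermediate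
8 | 1,3,5-trimethoxybenzene | COc1cc(OC)cc(OC)c1 | starting material
9 | 2-lithio-1,3,5-trimethoxybenzene (not isolated) | [Li]c1c(OC)cc(OC)cc1OC | intermediate
10 | 2-[4,5-dimethoxy-2-(triisopropylsilyloxy)phenyl]-1-(2,4,6-trimethoxyphenyl)ethanone | COc1cc(OC)c(C(=O)Cc2cc(OC)c(OC)cc2O[Si](C(C)C)(C(C)C)C(C)C)c(OC)c1 | intermediate
11 | 2-diazo-2-[4,5-dimethoxy-2-(triisopropylsilyloxy)phenyl]-1-(2,4,6-trimethoxyphenyl)ethanone | COc1cc(OC)c(C(=O)C(=[N+]=[N-])c2cc(OC)c(OC)cc2O[Si](C(C)C)(C(C)C)C(C)C)c(OC)c1 | intermediate
12 | 3-[4,5-dimethoxy-2-(triisopropylsilyloxy)phenyl]-5,7-dimethoxychroman-4-one (racemic) | COc1cc(OC)c2c(c1)OCC(c1cc(OC)c(OC)cc1O[Si](C(C)C)(C(C)C)C(C)C)C2=O | intermediate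
13 | 3-[4,5-dimethoxy-2-(triisopropylsilyloxy)phenyl]-5,7-dimethoxychromen-4-one | COc1cc(OC)c2c(c1)occ(-c1cc(OC)c(OC)cc1O[Si](C(C)C)(C(C)C)C(C)C)c2=O | intermediate
14 | caesium 2-(5,7-dimethoxy-4-oxochromen-3-yl)-4,5-dimethoxyphenoxide (not isolated) | COc1cc(OC)c2c(c1)occ(-c1cc(OC)c(OC)cc1[O-])c2=O.[Cs+] | intermediate
15 | 5,7-dimethoxy-3-(2,4,5-trimethoxyphenyl)chromen-4-one | COc1cc(OC)c2c(c1)occ(-c1cc(OC)c(OC)cc1OC)c2=O | intermediate
16 | 5-hydroxy-7-methoxy-3-(2,4,5-trimethoxyphenyl)chromen-4-one | COc1cc(O)c2c(c1)occ(-c1cc(OC)c(OC)cc1OC)c2=O | intermediate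
17 | 7-methoxy-3-(2,4,5-trimethoxyphenyl)chromene-4,5,8-trione | COC1=CC(=O)C2=C(OC=C(c3cc(OC)c(OC)cc3OC)C2=O)C1=O | intermediate
18 | 5,8-dihydroxy-7-methoxy-6-(3-methylbut-2-enyl)-3-(2,4,5-trimethoxyphenyl)chromen-4-one | COc1cc(OC)c(-c2coc3c(O)c(OC)c(CC=C(C)C)c(O)c3c2=O)cc1OC | target

**Step count**

Total: 12 steps. Longest linear sequence: 12 steps (1 → 18); the aryllithium 9 is made in situ within step 5.

**Steps most likely to fail**

Step 7 (the new method). The carbene may be diverted before it inserts into the O–CH3 bond. Possible diversions are attack on the methoxy oxygen with onward 1,2-methyl shift or demethylation of the oxonium ylide, Wolff rearrangement, insertion into a C–H bond of the silyl group, and dimerisation. The fallback is the classical deoxybenzoin isoflavone synthesis. It sets out from ketone 10: chelation-controlled mono-demethylation with BCl3 (CH2Cl2, −78 → 0 °C) should give 2-[4,5-dimethoxy-2-(triisopropylsilyloxy)phenyl]-1-(2-hydroxy-4,6-dimethoxyphenyl)ethanone F1. Heating F1 with N,N-dimethylformamide dimethyl acetal (PhMe, 90 °C) should form the enaminone 3-(dimethylamino)-2-[4,5-dimethoxy-2-(triisopropylsilyloxy)phenyl]-1-(2-hydroxy-4,6-dimethoxyphenyl)prop-2-en-1-one F2 (alkene geometry not controlled). F2 cyclises through the phenol with loss of dimethylamine to isoflavone 13, where the route is rejoined; steps 6 to 8 are bypassed.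

Step 12. The allylation may be misdirected: addition of the stannane to the C8 carbonyl with no onward shift, addition–elimination at C7 with loss of methoxide, acid-induced cyclisation of the prenyl group onto the 5-hydroxyl, or re-oxidation of the hydroquinone in air. The fallback is a radical C–H alkylation followed by reduction. It sets out from quinone 17: silver-catalysed decarboxylative alkylation (Jacobsen–Torssell type) with 4-methylpent-3-enoic acid, AgNO3 (cat.) and (NH4)2S2O8 in MeCN–H2O at 60 °C should place the prenyl radical, through its primary terminus, on the only free quinone carbon. This gives 7-methoxy-6-(3-methylbut-2-enyl)-3-(2,4,5-trimethoxyphenyl)chromene-4,5,8-trione F3. Reduction of F3 with aqueous Na2S2O4 (EtOAc–H2O, rt) returns to the route at target 18.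

Step 11. Hydrogen abstraction from the strongly chelated 5-hydroxyl by the nitroxyl radical may be slow, so that conversion stalls or the quinone decomposes in the aqueous medium. The fallback is a two-electron para-hydroxylation followed by a separate oxidation. It sets out from phenol 16: Elbs persulfate oxidation (K2S2O8, aq. NaOH, pyridine, 0 °C → rt) should give potassium 5-hydroxy-7-methoxy-4-oxo-3-(2,4,5-trimethoxyphenyl)chromen-8-yl sulfate F4. Hydrolysis of F4 (aq. HCl, Na2SO3, 80 °C) should give 5,8-dihydroxy-7-methoxy-3-(2,4,5-trimethoxyphenyl)chromen-4-one F5. Oxidation of F5 with Ag2O (Et2O, MgSO4, rt) returns to the route at quinone 17.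

**Further compounds**

F1 | step 7 | 2-[4,5-dimethoxy-2-(triisopropylsilyloxy)phenyl]-1-(2-hydroxy-4,6-dimethoxyphenyl)ethanone | COc1cc(O)c(C(=O)Cc2cc(OC)c(OC)cc2O[Si](C(C)C)(C(C)C)C(C)C)c(OC)c1
F2 | step 7 | 3-(dimethylamino)-2-[4,5-dimethoxy-2-(triisopropylsilyloxy)phenyl]-1-(2-hydroxy-4,6-dimethoxyphenyl)prop-2-en-1-one | COc1cc(O)c(C(=O)C(=CN(C)C)c2cc(OC)c(OC)cc2O[Si](C(C)C)(C(C)C)C(C)C)c(OC)c1
F3 | step 12 | 7-methoxy-6-(3-methylbut-2-enyl)-3-(2,4,5-trimethoxyphenyl)chromene-4,5,8-trione | COC1=C(CC=C(C)C)C(=O)C2=C(OC=C(c3cc(OC)c(OC)cc3OC)C2=O)C1=O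
F4 | step 11 | potassium 5-hydroxy-7-methoxy-4-oxo-3-(2,4,5-trimethoxyphenyl)chromen-8-yl sulfate | COc1cc(O)c2c(occ(-c3cc(OC)c(OC)cc3OC)c2=O)c1OS(=O)(=O)[O-].[K+]
F5 | step 11 | 5,8-dihydroxy-7-methoxy-3-(2,4,5-trimethoxyphenyl)chromen-4-one | COc1cc(O)c2c(occ(-c3cc(OC)c(OC)cc3OC)c2=O)c1O
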